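A small charge of X, 0.10 M in the grey run, meets 0.80 M of J and 0.40 M of D, and 72.5% of it stands after 40.0 s. The amber run, with 0.13 M, keeps 73.7% at that time, so the loss looks pseudo-first-order in X.

| flask | X | D | J | remark | time |
|---|---|---|---|---|---|
| amber | 0.13 M | 0.40 M | 0.80 M | run made earlier |  |
| grey | 0.10 M | 0.40 M | 0.80 M | run made earlier |  |
| west | 0.20 M | 0.400 M | 0.800 M |  | 3.0 min |
| south | 0.20 M | 0.600 M | 0.800 M |  | 3.0 min |

| run | time / s | X / % | L / % | Q / % | E / % |
|---|---|---|---|---|---|
| amber | 10.0 | 90.6 | 1.5 | 3.9 | 3.2 |
| amber | 15.0 | 85.8 | 1.4 | 7.3 | 2.7 |
| amber | 25.0 | 79.7 | 3.1 | 14.1 | 2.5 |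
| amber | 40.0 | 73.7 | 4.1 | 18.7 | 3.1 |
| grey | 10.0 | 90.2 | 2.0 | 5.9 | 3.7 |
| grey | 20.0 | 84.3 | 3.0 | 11.6 | 2.6 |
| grey | 40.0 | 72.5 | 2.7 | 20.5 | 3.2 |

(each reading ± 0.5 percentage points)

- percentages count the X that a species holds: one L counts as two
- what was read earlier has a scatter of 0.5 percentage points, one standard deviation

- which of these there is most of at the end, counted by the X in it, west (X / E / L / Q)
- which of these there is most of at the end, counted by the X in it, south (X / E / L / Q)
- how much there is at the end of the one of these that leads, in percent of the X charged: west
- how much there is at the end of the one of these that leads, in percent of the X charged: south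

Yet two stretches of grey disagree: its first-order constant reads 0.0103 /s over the first 10.0 s, but 0.00728 /s from there to 40.0 s. The X lost in grey by then, 0.0275 M, is hardly any of the J, so one for one it takes too little J to explain the fall in the constant. A reading that fits is that J and D spend each other. The later constant in grey still reads 70.7% of the early one, which fits J, the bigger charge, as the partner of X that outlasts the pairing.

This reckoning takes the pairing as finished from the start, one for one, with D as limiting reagent. That leaves 0.400 M in west and 0.200 M in south of free J, the charge of J minus the charge of D. Scaling the early constant by free J over charged J gives 0.00516 /s for west and 0.00258 /s for south. The X left at the asked time reckons to 39.5% in west and 62.9% in south. By this estimate south keeps more X than it converts, so the reckoning puts X in the lead there. For west, amber's last product share gives an estimate of 43.7% of Q, more than the reckoned X, so the reckoning puts Q in the lead there, by a narrow margin.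

The forecast differs on south: Q at 54% in west and Q at 66% in south, “the D dependence is a guess”.

The flask gives Q at 39.0% in west and X at 52.1% in south.

    X + J → E (k = 0.0142 /M/s)
    J + D → Z (k = 0.128 /M/s)
    E + Z → Q (k = 1.29 /M/s)
    2 Z → G (k = 0.153 /M/s)
    X + E → L (k = 0.191 /M/s)

West ends with 31.8% of X and south with 52.1%, below the reckoned 39.5% and 62.9%. At the end of west J stands at 36% of its charge, less than the reckoned free J of 0.400 M, which is 50.0% of that charge. For the neighbour of west charged with 0.16 M of D, the same reckoning gives 0.640 M of free J, a constant of 0.00825 /s and an estimate of 22.6% of X left. That neighbour ends with D at 0% and J at 63% of their charges, and with X at 14.7%.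

The readings were generated by integration from invented constants; the scatter is artificial.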